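**Plan**

- Numbering: ring A is the 3-furyl ring, ring B the central furan (O1, C2–C5), ring C the butenolide; the side chain runs from C1' (alkylidene carbon on C5 of ring C) to C9' (CH2 on C4 of ring B).
- Cuts, in retrosynthetic order: in ring C the C5=C1' enol-lactone alkene (dehydration), O1–C5 (epoxide-opening lactonisation) and C3=C4 (Z-olefination); in the chain C5–C1' (E-olefination, later epoxidised), C3'–C4' (Negishi), C4'=C5' (iodo-olefination), C6'=C7' (cross-metathesis) and C8'–C9' (allylation); in ring B O1–C2 and C3–C4.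
- Enabling feature: ring B is a 2,4-disubstituted furan with the CH2 bridge to ring A on C2. C2, C3 and the bridge carbon form a propargyl unit; O1, C5, C4 and the carboxyl carbon on C4 form a β-alkoxyacrylate. Together they are a propargyl vinyl ether, which gold converts into the furan.
- Forward: ring A is bought as furan-3-carbaldehyde, ring B is closed in step 3, the chain is grown outwards from the ring B ester (steps 4–12), and ring C is closed last (steps 15–17).
- Stereochemistry: C2' (S) comes from methyl (R)-3-bromo-2-methylpropanoate; 6'E from thermodynamic cross-metathesis and 4'E from the Takai reaction; the 5E alkylidene from a trans epoxide, lactonisation with inversion and anti-elimination.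

Key step: step 3

Remark: the SMILES places the ring C oxygen trans to C2' across C5=C1', i.e. the less stable 5E alkylidene, and the endgame is built for that isomer; the two epoxide centres made in step 13 are sacrificial and only their trans relationship matters.

**Route**

Step 1
Reactants: 1 furan-3-carbaldehyde; 2 ethynylmagnesium bromide
Product: 3 1-(furan-3-yl)prop-2-yn-1-ol (racemic)
Conditions: THF, 0 °C
Reagents that add atoms: none
Why: Grignard 1,2-addition of the acetylide to the aldehyde; the carbinol centre is formed racemic, which is harmless because it ends as the CH2 bridge.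

Step 2
Reactants: 3 1-(furan-3-yl)prop-2-yn-1-ol; 4 ethyl propiolate
Product: 5 ethyl (2E)-3-{[1-(furan-3-yl)prop-2-yn-1-yl]oxy}prop-2-enoate (racemic)
Conditions: DABCO (10 mol %), CH2Cl2, 0 °C → rt
Reagents that add atoms: none
Why: Amine-catalysed oxa-Michael addition of the alcohol to the propiolate, which is known to give the E β-alkoxyacrylate.

Step 3
Reactants: 5 ethyl (2E)-3-{[1-(furan-3-yl)prop-2-yn-1-yl]oxy}prop-2-enoate
Product: 7 ethyl 5-(furan-3-ylmethyl)furan-3-carboxylate, via allenyl formyl ester 6 (not isolated)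
Conditions: Ph3PAuCl (2 mol %), AgBF4 (2 mol %), CH2Cl2, 0 °C → rt
Reagents that add atoms: none
Why: Cationic monovalent gold (from Ph3PAuCl and AgBF4) binds the terminal alkyne and triggers a propargyl Claisen [3,3] rearrangement through a six-membered array, in which the acrylate α-carbon bonds to the alkyne terminus (C3–C4 of ring B) while the propargylic C–O bond breaks, giving allenyl formyl ester 6. The enol oxygen of the formyl group of 6 then attacks the central carbon of the gold-bound allene in a 5-exo closure (O1–C2), and protodeauration with a proton shift aromatises ring B, the former carbinol carbon ending as the CH2 bridge. The closest known reaction is the gold-catalysed propargyl Claisen rearrangement and heterocyclisation of propargyl vinyl ethers made from β-alkoxyacrylates, which gives furan-3-carboxylates. No stereocentre is formed and the racemic centre of 5 is erased. The only selectivity needed is regiochemical and the ether connectivity fixes it, since only the 2,4-pattern can arise. The hazard is ionisation of the furyl-substituted propargylic ether, which a non-acidic catalyst, a weakly coordinating counter-ion and a low temperature should limit.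

Step 4
Reactants: 7 ethyl 5-(furan-3-ylmethyl)furan-3-carboxylate
Product: 8 [5-(furan-3-ylmethyl)furan-3-yl]methanol
Conditions: LiAlH4, THF, 0 °C
Reagents that add atoms: none
Why: Hydride reduction of the ester to the primary alcohol, to which both furan rings are inert.

Step 5
Reactants: 8 [5-(furan-3-ylmethyl)furan-3-yl]methanol
Product: 9 4-(bromomethyl)-2-(furan-3-ylmethyl)furan
Conditions: CBr4, PPh3, CH2Cl2, 0 °C; used at once
Reagents that add atoms: carbon tetrabromide, BrC(Br)(Br)Br
Why: Appel bromination under neutral conditions, chosen because furans and furylmethyl halides do not tolerate HBr.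

Step 6
Reactants: 9 4-(bromomethyl)-2-(furan-3-ylmethyl)furan; 10 allylmagnesium bromide
Product: 11 4-(but-3-en-1-yl)-2-(furan-3-ylmethyl)furan
Conditions: CuI (5 mol %), THF, −40 → 0 °C
Reagents that add atoms: none
Why: Copper-catalysed Grignard cross-coupling, an SN2 displacement of the reactive furylmethyl bromide by the allyl group.

Step 7
Reactants: 11 4-(but-3-en-1-yl)-2-(furan-3-ylmethyl)furan; 12 methacrolein
Product: 13 (2E)-5-[5-(furan-3-ylmethyl)furan-3-yl]-2-methylpent-2-enal
Conditions: 12 (5 equiv), second-generation Grubbs catalyst (H2IMes)(PCy3)Cl2Ru=CHPh (5 mol %), CH2Cl2, 40 °C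
Reagents that add atoms: none
Why: Olefin cross-metathesis of a terminal alkene with a 1,1-disubstituted enal that barely homodimerises, giving the E trisubstituted enal under thermodynamic control.

Step 8
Reactants: 13 (2E)-5-[5-(furan-3-ylmethyl)furan-3-yl]-2-methylpent-2-enal; 14 iodoform
Product: 15 2-(furan-3-ylmethyl)-4-[(3E,5E)-6-iodo-4-methylhexa-3,5-dien-1-yl]furan
Conditions: CrCl2 (6 equiv), THF–dioxane, 0 °C → rt, dark
Reagents that add atoms: none
Why: Takai iodo-olefination, in which the geminal dichromium species from iodoform adds to the aldehyde and eliminates to the E alkenyl iodide without touching the trisubstituted alkene.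

Step 9
Reactants: 15 2-(furan-3-ylmethyl)-4-[(3E,5E)-6-iodo-4-methylhexa-3,5-dien-1-yl]furan; 16 methyl (2R)-3-bromo-2-methylpropanoate
Product: 18 methyl (2S,4E,6E)-9-[5-(furan-3-ylmethyl)furan-3-yl]-2,6-dimethylnona-4,6-dienoate, via organozinc bromide 17 (not isolated)
Conditions: 16, Zn dust, I2 (5 mol %), DMA, 70 °C; then 15, Pd(PPh3)4 (5 mol %), THF, rt
Reagents that add atoms: none
Why: Negishi coupling of a zinc homoenolate with an alkenyl iodide under zerovalent palladium, which keeps both alkene geometries and carries the untouched α-centre of 16 into C2' (the descriptor changes from R to S only because the CIP ranking of the neighbours changes).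

Step 10
Reactants: 18 methyl (2S,4E,6E)-9-[5-(furan-3-ylmethyl)furan-3-yl]-2,6-dimethylnona-4,6-dienoate
Product: 19 (2S,4E,6E)-9-[5-(furan-3-ylmethyl)furan-3-yl]-2,6-dimethylnona-4,6-dienal
Conditions: i-Bu2AlH (1.1 equiv), CH2Cl2, −78 °C; used crude
Reagents that add atoms: none
Why: Partial reduction of the methyl ester, held at the aluminium hemiacetal at low temperature so that the aldehyde appears only on work-up and its α-centre is not exposed to base.

Step 11
Reactants: 19 (2S,4E,6E)-9-[5-(furan-3-ylmethyl)furan-3-yl]-2,6-dimethylnona-4,6-dienal; 20 triethyl phosphonoacetate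
Product: 21 ethyl (2E,4S,6E,8E)-11-[5-(furan-3-ylmethyl)furan-3-yl]-4,8-dimethylundeca-2,6,8-trienoate
Conditions: LiCl, DBU, MeCN, 0 °C → rt
Reagents that add atoms: none
Why: Horner–Wadsworth–Emmons olefination under Masamune–Roush conditions, which is E-selective and mild enough to keep the α-methyl aldehyde from epimerising.

Step 12
Reactants: 21 ethyl (2E,4S,6E,8E)-11-[5-(furan-3-ylmethyl)furan-3-yl]-4,8-dimethylundeca-2,6,8-trienoate
Product: 22 (2E,4S,6E,8E)-11-[5-(furan-3-ylmethyl)furan-3-yl]-4,8-dimethylundeca-2,6,8-trien-1-ol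
Conditions: i-Bu2AlH (2.5 equiv), CH2Cl2, −78 °C
Reagents that add atoms: none
Why: 1,2-Reduction of the enoate to the allylic alcohol by the aluminium hydride, with no conjugate reduction.

Step 13
Reactants: 22 (2E,4S,6E,8E)-11-[5-(furan-3-ylmethyl)furan-3-yl]-4,8-dimethylundeca-2,6,8-trien-1-ol
Product: 23 [(2S,3S)-3-{(2S,4E,6E)-9-[5-(furan-3-ylmethyl)furan-3-yl]-6-methylnona-4,6-dien-2-yl}oxiran-2-yl]methanol
Conditions: Ti(OiPr)4 (10 mol %), L-(+)-diethyl tartrate (12 mol %), t-BuOOH, 4 Å molecular sieves, CH2Cl2, −20 °C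
Reagents that add atoms: tert-butyl hydroperoxide, CC(C)(C)OO
Why: Sharpless asymmetric epoxidation, in which the titanium tartrate delivers oxygen only to the allylic alcohol, so the diene and both furans are spared, and L-(+)-diethyl tartrate sets both new centres as the (2S,3S) trans epoxide from the E alkene.

Step 14
Reactants: 23 [(2S,3S)-3-{(2S,4E,6E)-9-[5-(furan-3-ylmethyl)furan-3-yl]-6-methylnona-4,6-dien-2-yl}oxiran-2-yl]methanol
Product: 24 (2R,3S)-3-{(2S,4E,6E)-9-[5-(furan-3-ylmethyl)furan-3-yl]-6-methylnona-4,6-dien-2-yl}oxirane-2-carbaldehyde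
Conditions: Dess–Martin periodinane, pyridine, CH2Cl2, 0 °C → rt
Reagents that add atoms: none
Why: Dess–Martin oxidation of the primary alcohol to the aldehyde under buffered conditions that leave the epoxide and its configuration intact (the C2 descriptor changes only by CIP ranking).

Step 15
Reactants: 24 (2R,3S)-3-{(2S,4E,6E)-9-[5-(furan-3-ylmethyl)furan-3-yl]-6-methylnona-4,6-dien-2-yl}oxirane-2-carbaldehyde; 25 ethyl 2-[bis(2,2,2-trifluoroethoxy)phosphoryl]propanoate
Product: 26 ethyl (2Z)-3-[(2S,3S)-3-{(2S,4E,6E)-9-[5-(furan-3-ylmethyl)furan-3-yl]-6-methylnona-4,6-dien-2-yl}oxiran-2-yl]-2-methylprop-2-enoate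
Conditions: 25, KN(SiMe3)2, 18-crown-6, THF, −78 °C; then 24
Reagents that add atoms: none
Why: Still–Gennari variant of the Horner–Wadsworth–Emmons reaction, whose trifluoroethyl phosphonate eliminates under kinetic control to the Z trisubstituted enoate and so places the ester carbonyl beside the epoxide.

Step 16
Reactants: 26 ethyl (2Z)-3-[(2S,3S)-3-{(2S,4E,6E)-9-[5-(furan-3-ylmethyl)furan-3-yl]-6-methylnona-4,6-dien-2-yl}oxiran-2-yl]-2-methylprop-2-enoate
Product: 27 (5R)-5-{(1S,2S,4E,6E)-9-[5-(furan-3-ylmethyl)furan-3-yl]-1-hydroxy-2,6-dimethylnona-4,6-dien-1-yl}-3-methylfuran-2(5H)-one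
Conditions: CSA (20 mol %), H2O (2 equiv), CH2Cl2, 0 °C → rt
Reagents that add atoms: water, O
Why: Acid-catalysed 5-exo epoxide-opening lactonisation, in which the ester carbonyl oxygen attacks the allylic epoxide carbon from the rear so that C5 forms with inversion while the carbinol keeps its configuration (the erythro hydroxy butenolide), and water then cleaves the ethoxy oxocarbenium ion to lactone and ethanol.

Step 17
Reactants: 27 (5R)-5-{(1S,2S,4E,6E)-9-[5-(furan-3-ylmethyl)furan-3-yl]-1-hydroxy-2,6-dimethylnona-4,6-dien-1-yl}-3-methylfuran-2(5H)-one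
Product: 28 (5E)-5-{(2S,4E,6E)-9-[5-(furan-3-ylmethyl)furan-3-yl]-2,6-dimethylnona-4,6-dien-1-ylidene}-3-methylfuran-2(5H)-one
Conditions: PPh3, DEAD, THF, −30 °C → rt, dark
Reagents that add atoms: none
Why: Mitsunobu-type dehydration, a stereospecific anti β-elimination known for γ-(α-hydroxyalkyl)butenolides, in which the oxyphosphonium group and the acidic C5–H leave antiperiplanar, so the erythro alcohol gives the alkene with C2' cis to C4–H (5E) and C2' itself is untouched.

**Compound list**

1 | furan-3-carbaldehyde | O=Cc1ccoc1 | starting material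
2 | ethynylmagnesium bromide | C#C[Mg]Br | starting material
3 | 1-(furan-3-yl)prop-2-yn-1-ol (racemic) | OC(C#C)c1ccoc1 | intermediate
4 | ethyl propiolate | CCOC(=O)C#C | starting material
5 | ethyl (2E)-3-{[1-(furan-3-yl)prop-2-yn-1-yl]oxy}prop-2-enoate (racemic) | CCOC(=O)/C=C/OC(C#C)c1ccoc1 | intermediate
6 | ethyl 2-formyl-5-(furan-3-yl)penta-3,4-dienoate (allenyl formyl ester, stereoisomer mixture, formed in the flask) | CCOC(=O)C(C=O)C=C=Cc1ccoc1 | intermediate
7 | ethyl 5-(furan-3-ylmethyl)furan-3-carboxylate | CCOC(=O)c1coc(Cc2ccoc2)c1 | intermediate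
8 | [5-(furan-3-ylmethyl)furan-3-yl]methanol | OCc1coc(Cc2ccoc2)c1 | intermediate
9 | 4-(bromomethyl)-2-(furan-3-ylmethyl)furan | BrCc1coc(Cc2ccoc2)c1 | intermediate
10 | allylmagnesium bromide | C=CC[Mg]Br | starting material
11 | 4-(but-3-en-1-yl)-2-(furan-3-ylmethyl)furan | C=CCCc1coc(Cc2ccoc2)c1 | intermediate
12 | methacrolein (2-methylprop-2-enal) | CC(=C)C=O | starting material
13 | (2E)-5-[5-(furan-3-ylmethyl)furan-3-yl]-2-methylpent-2-enal | O=C/C(C)=C/CCc1coc(Cc2ccoc2)c1 | intermediate
14 | iodoform | IC(I)I | starting material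
15 | 2-(furan-3-ylmethyl)-4-[(3E,5E)-6-iodo-4-methylhexa-3,5-dien-1-yl]furan | I/C=C/C(C)=C/CCc1coc(Cc2ccoc2)c1 | intermediate
16 | methyl (2R)-3-bromo-2-methylpropanoate | COC(=O)[C@@H](C)CBr | starting material
17 | [(2R)-3-methoxy-2-methyl-3-oxopropyl]zinc bromide (organozinc bromide, formed in the flask) | COC(=O)[C@@H](C)C[Zn]Br | intermediate
18 | methyl (2S,4E,6E)-9-[5-(furan-3-ylmethyl)furan-3-yl]-2,6-dimethylnona-4,6-dienoate | COC(=O)[C@@H](C)C/C=C/C(C)=C/CCc1coc(Cc2ccoc2)c1 | intermediate
19 | (2S,4E,6E)-9-[5-(furan-3-ylmethyl)furan-3-yl]-2,6-dimethylnona-4,6-dienal | O=C[C@@H](C)C/C=C/C(C)=C/CCc1coc(Cc2ccoc2)c1 | intermediate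
20 | triethyl phosphonoacetate | CCOC(=O)CP(=O)(OCC)OCC | starting material
21 | ethyl (2E,4S,6E,8E)-11-[5-(furan-3-ylmethyl)furan-3-yl]-4,8-dimethylundeca-2,6,8-trienoate | CCOC(=O)/C=C/[C@@H](C)C/C=C/C(C)=C/CCc1coc(Cc2ccoc2)c1 | intermediate
22 | (2E,4S,6E,8E)-11-[5-(furan-3-ylmethyl)furan-3-yl]-4,8-dimethylundeca-2,6,8-trien-1-ol | OC/C=C/[C@@H](C)C/C=C/C(C)=C/CCc1coc(Cc2ccoc2)c1 | intermediate
23 | [(2S,3S)-3-{(2S,4E,6E)-9-[5-(furan-3-ylmethyl)furan-3-yl]-6-methylnona-4,6-dien-2-yl}oxiran-2-yl]methanol | OC[C@@H]1O[C@H]1[C@@H](C)C/C=C/C(C)=C/CCc2coc(Cc3ccoc3)c2 | intermediate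
24 | (2R,3S)-3-{(2S,4E,6E)-9-[5-(furan-3-ylmethyl)furan-3-yl]-6-methylnona-4,6-dien-2-yl}oxirane-2-carbaldehyde | O=C[C@@H]1O[C@H]1[C@@H](C)C/C=C/C(C)=C/CCc2coc(Cc3ccoc3)c2 | intermediate
25 | ethyl 2-[bis(2,2,2-trifluoroethoxy)phosphoryl]propanoate | CCOC(=O)C(C)P(=O)(OCC(F)(F)F)OCC(F)(F)F | starting material
26 | ethyl (2Z)-3-[(2S,3S)-3-{(2S,4E,6E)-9-[5-(furan-3-ylmethyl)furan-3-yl]-6-methylnona-4,6-dien-2-yl}oxiran-2-yl]-2-methylprop-2-enoate | CCOC(=O)/C(C)=C\[C@@H]1O[C@H]1[C@@H](C)C/C=C/C(C)=C/CCc2coc(Cc3ccoc3)c2 | intermediate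
27 | (5R)-5-{(1S,2S,4E,6E)-9-[5-(furan-3-ylmethyl)furan-3-yl]-1-hydroxy-2,6-dimethylnona-4,6-dien-1-yl}-3-methylfuran-2(5H)-one | CC1=C[C@H]([C@@H](O)[C@@H](C)C/C=C/C(C)=C/CCc2coc(Cc3ccoc3)c2)OC1=O | intermediate
28 | (5E)-5-{(2S,4E,6E)-9-[5-(furan-3-ylmethyl)furan-3-yl]-2,6-dimethylnona-4,6-dien-1-ylidene}-3-methylfuran-2(5H)-one | CC1=C/C(=C\[C@@H](C)C/C=C/C(C)=C/CCc2coc(Cc3ccoc3)c2)OC1=O | target

**Step count and main risks**

Total step count: 17. Longest linear sequence: 17 steps (1 to 28); all other inputs are bought.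

Step 3. The gold catalyst may ionise the propargylic C–O bond next to ring A, or be tied up as an acetylide at the terminal alkyne, so that 5 is consumed without closing ring B. The fallback sets out from 1 and joins the two furans by cross-coupling instead. Compound 1 is reduced with NaBH4 to furan-3-ylmethanol F1, which PBr3 converts into 3-(bromomethyl)furan F2. Zinc insertion gives (furan-3-ylmethyl)zinc bromide F3, and its Negishi coupling (Pd(PPh3)4, THF) with purchased ethyl 5-bromofuran-3-carboxylate gives 7, where the route is rejoined.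

Step 16. The acid may degrade the two furans, or the epoxide may open with some cationic character or in the 6-endo sense, so that the erythro relationship needed for the 5E alkene is not set cleanly. The fallback sets out from 19 and forms the C5–C1' bond directly. 3-Methylfuran-2(5H)-one is silylated (Me3SiCl, Et3N) to 3-methyl-2-[(trimethylsilyl)oxy]furan F4. Its fluoride-initiated vinylogous Mukaiyama aldol addition to 19 (anhydrous Bu4NF, THF, −78 °C) should favour the erythro adducts, in contrast to the threo preference under Lewis acids. It would give 27 together with its erythro diastereomer (5S)-5-{(1R,2S,4E,6E)-9-[5-(furan-3-ylmethyl)furan-3-yl]-1-hydroxy-2,6-dimethylnona-4,6-dien-1-yl}-3-methylfuran-2(5H)-one F5. The threo adducts are removed by chromatography, both erythro alcohols are dehydrated to 28 in step 17, and the route is rejoined at 27.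

Step 8. E selectivity at the new iodoalkene may be incomplete and the light-sensitive dienyl iodide may be lost on the chromium salts. The fallback sets out from 13 and makes the iodide by syn-hydrometalation. Corey–Fuchs olefination (CBr4, PPh3) gives 4-[(3E)-6,6-dibromo-4-methylhexa-3,5-dien-1-yl]-2-(furan-3-ylmethyl)furan F6, and n-BuLi (THF, −78 °C) converts it into 2-(furan-3-ylmethyl)-4-[(3E)-4-methylhex-3-en-5-yn-1-yl]furan F7. Hydrozirconation with Cp2Zr(H)Cl followed by I2 gives 15 with the E geometry fixed by syn addition, and the route is rejoined at 15.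

**Further compounds**

F1 | step 3 | furan-3-ylmethanol | OCc1ccoc1
F2 | step 3 | 3-(bromomethyl)furan | BrCc1ccoc1
F3 | step 3 | (furan-3-ylmethyl)zinc bromide | Br[Zn]Cc1ccoc1
F4 | step 16 | 3-methyl-2-[(trimethylsilyl)oxy]furan | Cc1ccoc1O[Si](C)(C)C
F5 | step 16 | (5S)-5-{(1R,2S,4E,6E)-9-[5-(furan-3-ylmethyl)furan-3-yl]-1-hydroxy-2,6-dimethylnona-4,6-dien-1-yl}-3-methylfuran-2(5H)-one | CC1=C[C@@H]([C@H](O)[C@@H](C)C/C=C/C(C)=C/CCc2coc(Cc3ccoc3)c2)OC1=O
F6 | step 8 | 4-[(3E)-6,6-dibromo-4-methylhexa-3,5-dien-1-yl]-2-(furan-3-ylmethyl)furan | BrC(Br)=C/C(C)=C/CCc1coc(Cc2ccoc2)c1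
F7 | step 8 | 2-(furan-3-ylmethyl)-4-[(3E)-4-methylhex-3-en-5-yn-1-yl]furan | C#C/C(C)=C/CCc1coc(Cc2ccoc2)c1
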